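**Plan**

- Rings: A = guaiacyl ring on carbinol C7; B = central phenol carrying C8 and the CH2 to lactone C4; C = benzo ring of the dihydrobenzofuran; D = its 2-aryl ring.
- Cuts: (a) lactone C3–CH2(ring C) by enolate alkylation; (b) furan C3–C3a by a retro 1,2-shift to a flavanone; (c) C7–C8 of the ring A/B diol by aldol; (d) the lactone by Stobbe condensation, hydrogenation and lactonisation.
- Enabling feature: furan C3 holds both the benzo carbon C3a and a one-carbon arm (CH2OH) trans to ring D on C2. This is the pattern left when C4a of a (2S)-flavanone moves from C4 to C3 and the old carbonyl carbon C4 leaves the ring as an ester.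
- Forward: ketone 1 → bromide 2, used for both halves. East: 2 → chromone → flavanone → ring-contracted ester → benzylic bromide 14. West: 2 → arylacetic imide → anti-aldol with the ring A aldehyde → acetonide → lactone 32. Then 32 + 14 and deprotection.
- Stereochemistry: furan C2 from the Pd/PyOx conjugate addition, C3 from the shift itself; C7/C8 from an oxazolidinone auxiliary; lactone C4 from Rh/DuPhos hydrogenation; lactone C3 from anti alkylation.

Key step: step 4

Assumption: the sense of induction in steps 3 and 19 is assigned by analogy with the closest substrate classes (3-substituted cyclohexenones for the PyOx catalyst, itaconates for the DuPhos catalyst); should either run the other way, the antipodal ligand is used.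

**Route**

Step 1
Reactants: 1 1-(2-hydroxy-3-methoxyphenyl)ethanone
Product: 2 1-(5-bromo-2-hydroxy-3-methoxyphenyl)ethanone
Conditions: NBS, MeCN, 0 °C → rt
Reagents that add atoms: N-bromosuccinimide, O=C1CCC(=O)N1Br
Why: Electrophilic aromatic bromination is steered by the phenol, whose two ortho positions are blocked, so bromine should enter only para to OH.

Step 2
Reactants: 2 1-(5-bromo-2-hydroxy-3-methoxyphenyl)ethanone; 3 N,N-dimethylformamide dimethyl acetal
Product: 5 6-bromo-8-methoxy-4H-chromen-4-one, via enaminone 4 (not isolated)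
Conditions: toluene, 110 °C; then conc. HCl, CH2Cl2, 40 °C
Reagents that add atoms: none
Why: Enaminone route to chromones: the acetyl CH3 condenses with the formamide acetal, and acid then makes the phenol add to the β-carbon (6-endo addition–elimination) with loss of dimethylamine.

Step 3
Reactants: 5 6-bromo-8-methoxy-4H-chromen-4-one; 6 (4-benzyloxy-3-methoxyphenyl)boronic acid
Product: 7 (2S)-2-(4-benzyloxy-3-methoxyphenyl)-6-bromo-8-methoxychroman-4-one
Conditions: Pd(OCOCF3)2 (5 mol%), (R)-4-tert-butyl-2-(2-pyridyl)-4,5-dihydrooxazole [(R)-t-BuPyOx, 6 mol%], NH4PF6 (30 mol%), H2O (5 equiv), ClCH2CH2Cl, 60 °C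
Reagents that add atoms: none
Why: Asymmetric conjugate addition of an arylboronic acid to a chromone under divalent palladium with a pyridine–oxazoline ligand: transmetallation, enantio-determining carbopalladation of C2=C3 on the enone face left open by the tert-butyl group of the (R)-ligand, and protonolysis of the palladium enolate should set C2 as S, and since palladium stays divalent throughout the aryl bromide is not activated.

Step 4
Reactants: 7 (2S)-2-(4-benzyloxy-3-methoxyphenyl)-6-bromo-8-methoxychroman-4-one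
Product: 8 methyl (2S,3S)-2-(4-benzyloxy-3-methoxyphenyl)-5-bromo-7-methoxy-2,3-dihydrobenzofuran-3-carboxylate (2,3-trans)
Conditions: PhI(OAc)2 (1.3 equiv), conc. H2SO4 (2 equiv), HC(OMe)3, 0 °C → rt
Reagents that add atoms: trimethyl orthoformate, COC(OC)OC
Why: In acidic HC(OMe)3 the ketone of 7 equilibrates with its dimethyl ketal and 4-methoxy enol ether, which the electrophilic trivalent iodine reagent attacks at C3 anti to the equatorial 2-aryl group; the benzo carbon C4a, anti-periplanar to the equatorial C3–I bond, then shifts from C4 to C3 as PhI leaves (iodine falls to the monovalent state) and the dimethoxycarbenium ion left at C4 ends as the methyl ester. The closest known reaction type is the hypervalent-iodine or Tl(NO3)3 oxidative ring contraction of flavanones to methyl trans-2-aryl-2,3-dihydrobenzofuran-3-carboxylates, a semipinacol-type 1,2-aryl shift known also for enantioenriched 8-alkoxyflavanones with a 3,4-dioxygenated 2-aryl group. The five-membered ring is not closed end to end but arises by contraction of the pyranone, the C3–C4a bond forming as C4–C4a breaks in a suprafacial 1,2-shift, so no cyclisation-mode constraint applies. C2 is not involved and keeps the S configuration from step 3; the new C3 centre is controlled by C2, because iodination anti to ring D followed by inversion at C3 places the ester trans to ring D, which is also the thermodynamic arrangement of this epimerisable ester. The step needs C4a to migrate in preference to the 2-aryl group (isoflavone path), to elimination (flavone path) and to simple α-methoxylation: the ketal makes C4 a donor-stabilised migration origin, the ring oxygen ortho to C4a raises its migratory aptitude, and the bromine para to that oxygen and the benzyl ether are inert to the reagent.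

Step 5
Reactants: 8 methyl (2S,3S)-2-(4-benzyloxy-3-methoxyphenyl)-5-bromo-7-methoxy-2,3-dihydrobenzofuran-3-carboxylate
Product: 9 [(2S,3R)-2-(4-benzyloxy-3-methoxyphenyl)-5-bromo-7-methoxy-2,3-dihydrobenzofuran-3-yl]methanol
Conditions: LiBH4, THF, 0 °C → rt
Reagents that add atoms: none
Why: Chemoselective ester reduction by LiBH4 (aryl bromide, benzyl ether and ring survive) leaves C2 and C3 as they are, the C3 descriptor changing from S to R only because CH2OH ranks below C2.

Step 6
Reactants: 9 [(2S,3R)-2-(4-benzyloxy-3-methoxyphenyl)-5-bromo-7-methoxy-2,3-dihydrobenzofuran-3-yl]methanol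
Product: 10 tert-butyldimethylsilyl ether of 9
Conditions: TBSCl, imidazole, CH2Cl2, rt
Reagents that add atoms: tert-butyldimethylsilyl chloride, CC(C)(C)[Si](C)(C)Cl
Why: Routine silylation of a primary alcohol, needed so that no acidic proton is present during the lithiation and the later enolate alkylation.

Step 7
Reactants: 10 tert-butyldimethylsilyl ether of 9
Product: 12 (2S,3R)-2-(4-benzyloxy-3-methoxyphenyl)-3-[(tert-butyldimethylsilyloxy)methyl]-7-methoxy-2,3-dihydrobenzofuran-5-carbaldehyde, via aryllithium 11 (not isolated)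
Conditions: n-BuLi, THF, −78 °C; then DMF, −78 → 0 °C; then H2O
Reagents that add atoms: N,N-dimethylformamide, CN(C)C=O
Why: Bromine–lithium exchange at −78 °C outruns deprotonation at the benzylic positions, and the aryllithium is formylated by DMF (Bouveault aldehyde synthesis).

Step 8
Reactants: 12 the 5-carbaldehyde
Product: 13 [(2S,3R)-2-(4-benzyloxy-3-methoxyphenyl)-3-[(tert-butyldimethylsilyloxy)methyl]-7-methoxy-2,3-dihydrobenzofuran-5-yl]methanol
Conditions: NaBH4, MeOH/THF, 0 °C
Reagents that add atoms: none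
Why: Borohydride reduction of an aromatic aldehyde, with no other reducible group present.

Step 9
Reactants: 13 the 5-(hydroxymethyl) compound
Product: 14 (2S,3R)-2-(4-benzyloxy-3-methoxyphenyl)-5-(bromomethyl)-3-[(tert-butyldimethylsilyloxy)methyl]-7-methoxy-2,3-dihydrobenzofuran
Conditions: CBr4, PPh3, CH2Cl2, 0 °C
Reagents that add atoms: carbon tetrabromide, BrC(Br)(Br)Br
Why: Appel bromination converts the benzylic alcohol under neutral conditions that spare the silyl ether and the acid-sensitive benzylic C2–O bond.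

Step 10
Reactants: 2 1-(5-bromo-2-hydroxy-3-methoxyphenyl)ethanone
Product: 15 1-(2-benzyloxy-5-bromo-3-methoxyphenyl)ethanone
Conditions: BnBr, K2CO3, DMF, 60 °C
Reagents that add atoms: benzyl bromide, BrCc1ccccc1
Why: Williamson etherification of the hydrogen-bonded phenol, which protects it as the same benzyl ether used on rings A and D.

Step 11
Reactants: 15 1-(2-benzyloxy-5-bromo-3-methoxyphenyl)ethanone
Product: 16 methyl 2-(2-benzyloxy-5-bromo-3-methoxyphenyl)acetate
Conditions: PhI(OAc)2 (1.2 equiv), conc. H2SO4 (2 equiv), HC(OMe)3, rt → 50 °C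
Reagents that add atoms: trimethyl orthoformate, COC(OC)OC
Why: Oxidative 1,2-aryl shift of an aryl methyl ketone with trivalent iodine in acidic orthoformate, the open-chain counterpart of step 4: the enol ether is attacked at CH2 and the ortho-alkoxy aryl group migrates as PhI leaves, giving the methyl arylacetate.

Step 12
Reactants: 16 methyl 2-(2-benzyloxy-5-bromo-3-methoxyphenyl)acetate
Product: 17 2-(2-benzyloxy-5-bromo-3-methoxyphenyl)acetic acid
Conditions: LiOH, THF/MeOH/H2O, rt; then 1 M HCl
Reagents that add atoms: lithium hydroxide, [Li+].[OH-]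
Why: Saponification of a methyl ester, with nothing else in 16 base-labile.

Step 13
Reactants: 17 2-(2-benzyloxy-5-bromo-3-methoxyphenyl)acetic acid; 18 (S)-4-benzyloxazolidin-2-one
Product: 20 (4S)-4-benzyl-3-[2-(2-benzyloxy-5-bromo-3-methoxyphenyl)acetyl]oxazolidin-2-one, via mixed pivalic anhydride 19 (not isolated)
Conditions: t-BuCOCl, Et3N, THF, −20 °C; then 18, LiCl, −20 °C → rt
Reagents that add atoms: none
Why: N-Acylation of the oxazolidinone auxiliary through the mixed pivalic anhydride under LiCl/Et3N, the usual way to Evans imides from arylacetic acids.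

Step 14
Reactants: 20 the (4S)-arylacetyl imide; 21 4-benzyloxy-3-methoxybenzaldehyde
Product: 23 (4S)-4-benzyl-3-[(2R,3S)-2-(2-benzyloxy-5-bromo-3-methoxyphenyl)-3-(4-benzyloxy-3-methoxyphenyl)-3-hydroxypropanoyl]oxazolidin-2-one (2,3-anti), via trimethylsilyl ether 22 (not isolated)
Conditions: MgCl2 (20 mol%), Et3N (2 equiv), Me3SiCl (1.5 equiv), EtOAc, 23 °C; then CF3CO2H (cat.), MeOH, 0 °C
Reagents that add atoms: none
Why: MgCl2-catalysed anti-aldol reaction of an N-acyloxazolidinone with a non-enolisable aromatic aldehyde (Evans anti-aldol): soft enolisation gives the chelated Z magnesium enolate, which should add to 21 on the face away from the benzyl group of the (S)-auxiliary through a boat-like transition state to set C8 and C7 as the 2R,3S anti pair, silylation of the aldolate by Me3SiCl turning the catalyst over and blocking retro-aldol.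

Step 15
Reactants: 23 the anti-aldol adduct
Product: 24 (1S,2S)-2-(2-benzyloxy-5-bromo-3-methoxyphenyl)-1-(4-benzyloxy-3-methoxyphenyl)propane-1,3-diol
Conditions: LiBH4, THF, MeOH (1 equiv), 0 °C
Reagents that add atoms: none
Why: Reductive removal of the auxiliary with LiBH4 gives the 1,3-diol without touching C7 or C8 (the C8 descriptor changes from R to S only because CH2OH ranks below C7), and the auxiliary is recovered.

Step 16
Reactants: 24 the (1S,2S)-diol
Product: 25 (4S,5S)-5-(2-benzyloxy-5-bromo-3-methoxyphenyl)-4-(4-benzyloxy-3-methoxyphenyl)-2,2-dimethyl-1,3-dioxane (4,5-trans)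
Conditions: Me2C(OMe)2, PPTS (cat.), acetone, rt
Reagents that add atoms: 2,2-dimethoxypropane, COC(C)(C)OC
Why: Acetonide formation by transketalisation of the 1,3-diol, the anti diol giving the trans-4,5-diaryl-1,3-dioxane with both aryl groups equatorial.

Step 17
Reactants: 25 the bromo acetonide
Product: 27 4-benzyloxy-3-[(4S,5S)-4-(4-benzyloxy-3-methoxyphenyl)-2,2-dimethyl-1,3-dioxan-5-yl]-5-methoxybenzaldehyde, via aryllithium 26 (not isolated)
Conditions: n-BuLi, THF, −78 °C; then DMF, −78 → 0 °C; then H2O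
Reagents that add atoms: N,N-dimethylformamide, CN(C)C=O
Why: Bromine–lithium exchange followed by formylation with DMF (Bouveault aldehyde synthesis), to which the acetonide and the benzyl ethers are inert at −78 °C.

Step 18
Reactants: 27 the ring B aldehyde; 28 dimethyl succinate
Product: 29 (E)-4-aryl-3-(methoxycarbonyl)but-3-enoic acid (aryl = the substituted phenyl of 27)
Conditions: KOt-Bu, t-BuOH, 60 °C; then 1 M HCl to pH 3, 0 °C
Reagents that add atoms: none
Why: Stobbe condensation: the succinate enolate adds to the non-enolisable aldehyde, the alkoxide closes to a paraconate, and E1cB opening gives the E half-ester with the free acid on the CH2 arm, which fixes which carbonyl is reduced later.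

Step 19
Reactants: 29 the Stobbe half-ester
Product: 30 (3R)-4-aryl-3-(methoxycarbonyl)butanoic acid
Conditions: [Rh(cod)((S,S)-Et-DuPhos)]BF4 (1 mol%), H2 (5 bar), NaOMe (10 mol%), MeOH, 25 °C
Reagents that add atoms: none
Why: Asymmetric hydrogenation of a Stobbe half-ester (β-aryl itaconate) with a cationic rhodium–bisphospholane catalyst: the carboxylate arm chelates rhodium and the (S,S)-ligand should deliver H2 to the face that gives the R centre, while benzyl ethers are not cleaved by the homogeneous catalyst.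

Step 20
Reactants: 30 the saturated half-ester
Product: 32 (4R)-4-(arylmethyl)dihydrofuran-2(3H)-one (aryl as in 27), via hydroxy acid 31 (not isolated)
Conditions: KOH (1 equiv), EtOH; CaCl2, NaBH4, EtOH, −10 °C → rt; then 1 M HCl to pH 3, 0 °C → rt
Reagents that add atoms: none
Why: Ca(BH4)2 reduces the methyl ester but not the potassium carboxylate, and acidification closes the γ-hydroxy acid to the β-substituted butyrolactone (5-exo-trig lactonisation) with the stereocentre untouched, the established route from Stobbe half-esters to 4-benzylbutyrolactones.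

Step 21
Reactants: 32 the (4R)-lactone; 14 the benzylic bromide
Product: 34 fully protected target (3R,4R-trans lactone), via lithium enolate 33 (not isolated)
Conditions: LiN(SiMe3)2, THF, −78 °C; then 14, DMPU, −78 → −40 °C
Reagents that add atoms: none
Why: Alkylation of the lithium enolate of a 4-substituted butyrolactone with a benzylic bromide, the standard entry to dibenzylbutyrolactone lignans: the electrophile approaches anti to the C4 arylmethyl group, so the new C3 centre should be R, trans to C4.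

Step 22
Reactants: 34 fully protected target
Product: 35 tris(benzyl ether) of the target
Conditions: AcOH/THF/H2O (3:1:1), 40 °C
Reagents that add atoms: none
Why: Mild aqueous acetic acid hydrolyses the acetonide and the primary silyl ether while the ring B phenol is still benzylated, so the electron-rich benzylic carbinol at C7 cannot be trapped by that phenol as a second dihydrobenzofuran.

Step 23
Reactants: 35 tris(benzyl ether) of the target
Product: 36 CNP0199264.2
Conditions: H2 (1 atm), 10% Pd/C, EtOAc/MeOH, rt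
Reagents that add atoms: none
Why: Hydrogenolysis of the three aryl benzyl ethers over Pd/C at 1 atm, stopped at full conversion, should be much faster than cleavage of the benzylic C7–OH or furan C2–O bonds and frees the target.

**Compound list**

1 | 1-(2-hydroxy-3-methoxyphenyl)ethanone | CC(=O)c1cccc(OC)c1O | starting material
2 | 1-(5-bromo-2-hydroxy-3-methoxyphenyl)ethanone | CC(=O)c1cc(Br)cc(OC)c1O | intermediate
3 | N,N-dimethylformamide dimethyl acetal | COC(OC)N(C)C | starting material
4 | (E)-1-(5-bromo-2-hydroxy-3-methoxyphenyl)-3-(dimethylamino)prop-2-en-1-one | CN(C)/C=C/C(=O)c1cc(Br)cc(OC)c1O | intermediate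
5 | 6-bromo-8-methoxy-4H-chromen-4-one | O=c1ccoc2c(OC)cc(Br)cc12 | intermediate
6 | (4-benzyloxy-3-methoxyphenyl)boronic acid | COc1cc(B(O)O)ccc1OCc1ccccc1 | starting material
7 | (2S)-2-(4-benzyloxy-3-methoxyphenyl)-6-bromo-8-methoxychroman-4-one | O=C1C[C@@H](c2ccc(OCc3ccccc3)c(OC)c2)Oc2c(OC)cc(Br)cc12 | intermediate
8 | methyl (2S,3S)-2-(4-benzyloxy-3-methoxyphenyl)-5-bromo-7-methoxy-2,3-dihydrobenzofuran-3-carboxylate (trans) | COC(=O)[C@H]1c2cc(Br)cc(OC)c2O[C@@H]1c1ccc(OCc2ccccc2)c(OC)c1 | intermediate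
9 | [(2S,3R)-2-(4-benzyloxy-3-methoxyphenyl)-5-bromo-7-methoxy-2,3-dihydrobenzofuran-3-yl]methanol | OC[C@H]1c2cc(Br)cc(OC)c2O[C@@H]1c1ccc(OCc2ccccc2)c(OC)c1 | intermediate
10 | tert-butyldimethylsilyl ether of 9 | CC(C)(C)[Si](C)(C)OC[C@H]1c2cc(Br)cc(OC)c2O[C@@H]1c1ccc(OCc2ccccc2)c(OC)c1 | intermediate
11 | 5-lithio compound from 10 | CC(C)(C)[Si](C)(C)OC[C@H]1c2cc([Li])cc(OC)c2O[C@@H]1c1ccc(OCc2ccccc2)c(OC)c1 | intermediate
12 | (2S,3R)-2-(4-benzyloxy-3-methoxyphenyl)-3-[(tert-butyldimethylsilyloxy)methyl]-7-methoxy-2,3-dihydrobenzofuran-5-carbaldehyde | CC(C)(C)[Si](C)(C)OC[C@H]1c2cc(C=O)cc(OC)c2O[C@@H]1c1ccc(OCc2ccccc2)c(OC)c1 | intermediate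
13 | 5-(hydroxymethyl) analogue of 12 | CC(C)(C)[Si](C)(C)OC[C@H]1c2cc(CO)cc(OC)c2O[C@@H]1c1ccc(OCc2ccccc2)c(OC)c1 | intermediate
14 | 5-(bromomethyl) analogue of 12 | CC(C)(C)[Si](C)(C)OC[C@H]1c2cc(CBr)cc(OC)c2O[C@@H]1c1ccc(OCc2ccccc2)c(OC)c1 | intermediate
15 | 1-(2-benzyloxy-5-bromo-3-methoxyphenyl)ethanone | CC(=O)c1cc(Br)cc(OC)c1OCc1ccccc1 | intermediate
16 | methyl 2-(2-benzyloxy-5-bromo-3-methoxyphenyl)acetate | COC(=O)Cc1cc(Br)cc(OC)c1OCc1ccccc1 | intermediate
17 | 2-(2-benzyloxy-5-bromo-3-methoxyphenyl)acetic acid | OC(=O)Cc1cc(Br)cc(OC)c1OCc1ccccc1 | intermediate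
18 | (S)-4-benzyloxazolidin-2-one | O=C1N[C@@H](Cc2ccccc2)CO1 | starting material
19 | mixed anhydride of 17 with pivalic acid | CC(C)(C)C(=O)OC(=O)Cc1cc(Br)cc(OC)c1OCc1ccccc1 | intermediate
20 | (4S)-4-benzyl-3-[2-(2-benzyloxy-5-bromo-3-methoxyphenyl)acetyl]oxazolidin-2-one | O=C(Cc1cc(Br)cc(OC)c1OCc1ccccc1)N1[C@@H](Cc2ccccc2)COC1=O | intermediate
21 | 4-benzyloxy-3-methoxybenzaldehyde | COc1cc(C=O)ccc1OCc1ccccc1 | starting material
22 | O-trimethylsilyl ether of 23 | O=C([C@H](c1cc(Br)cc(OC)c1OCc1ccccc1)[C@H](O[Si](C)(C)C)c1ccc(OCc2ccccc2)c(OC)c1)N1[C@@H](Cc2ccccc2)COC1=O | intermediate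
23 | (4S)-4-benzyl-3-[(2R,3S)-2-(2-benzyloxy-5-bromo-3-methoxyphenyl)-3-(4-benzyloxy-3-methoxyphenyl)-3-hydroxypropanoyl]oxazolidin-2-one | O=C([C@H](c1cc(Br)cc(OC)c1OCc1ccccc1)[C@H](O)c1ccc(OCc2ccccc2)c(OC)c1)N1[C@@H](Cc2ccccc2)COC1=O | intermediate
24 | (1S,2S)-2-(2-benzyloxy-5-bromo-3-methoxyphenyl)-1-(4-benzyloxy-3-methoxyphenyl)propane-1,3-diol | COc1cc([C@@H](O)[C@H](CO)c2cc(Br)cc(OC)c2OCc2ccccc2)ccc1OCc1ccccc1 | intermediate
25 | (4S,5S)-5-(2-benzyloxy-5-bromo-3-methoxyphenyl)-4-(4-benzyloxy-3-methoxyphenyl)-2,2-dimethyl-1,3-dioxane | CC1(C)OC[C@H](c2cc(Br)cc(OC)c2OCc2ccccc2)[C@@H](c2ccc(OCc3ccccc3)c(OC)c2)O1 | intermediate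
26 | aryllithium from 25 | CC1(C)OC[C@H](c2cc([Li])cc(OC)c2OCc2ccccc2)[C@@H](c2ccc(OCc3ccccc3)c(OC)c2)O1 | intermediate
27 | 4-benzyloxy-3-[(4S,5S)-4-(4-benzyloxy-3-methoxyphenyl)-2,2-dimethyl-1,3-dioxan-5-yl]-5-methoxybenzaldehyde | CC1(C)OC[C@H](c2cc(C=O)cc(OC)c2OCc2ccccc2)[C@@H](c2ccc(OCc3ccccc3)c(OC)c2)O1 | intermediate
28 | dimethyl succinate | COC(=O)CCC(=O)OC | starting material
29 | (E)-4-aryl-3-(methoxycarbonyl)but-3-enoic acid, aryl = substituted phenyl of 27 | CC1(C)OC[C@H](c2cc(/C=C(\CC(=O)O)C(=O)OC)cc(OC)c2OCc2ccccc2)[C@@H](c2ccc(OCc3ccccc3)c(OC)c2)O1 | intermediate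
30 | (3R)-4-aryl-3-(methoxycarbonyl)butanoic acid | CC1(C)OC[C@H](c2cc(C[C@H](CC(=O)O)C(=O)OC)cc(OC)c2OCc2ccccc2)[C@@H](c2ccc(OCc3ccccc3)c(OC)c2)O1 | intermediate
31 | (3R)-4-aryl-3-(hydroxymethyl)butanoic acid | CC1(C)OC[C@H](c2cc(C[C@H](CC(=O)O)CO)cc(OC)c2OCc2ccccc2)[C@@H](c2ccc(OCc3ccccc3)c(OC)c2)O1 | intermediate
32 | (4R)-4-(arylmethyl)dihydrofuran-2(3H)-one | CC1(C)OC[C@H](c2cc(C[C@H]3COC(=O)C3)cc(OC)c2OCc2ccccc2)[C@@H](c2ccc(OCc3ccccc3)c(OC)c2)O1 | intermediate
33 | lithium enolate of 32 | CC1(C)OC[C@H](c2cc(C[C@H]3COC(O[Li])=C3)cc(OC)c2OCc2ccccc2)[C@@H](c2ccc(OCc3ccccc3)c(OC)c2)O1 | intermediate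
34 | fully protected target: (3R,4R)-lactone with diol acetonide, three aryl benzyl ethers and the silyl ether | CC1(C)OC[C@H](c2cc(C[C@H]3COC(=O)[C@@H]3Cc3cc(OC)c4c(c3)[C@H](CO[Si](C)(C)C(C)(C)C)[C@@H](c3ccc(OCc5ccccc5)c(OC)c3)O4)cc(OC)c2OCc2ccccc2)[C@@H](c2ccc(OCc3ccccc3)c(OC)c2)O1 | intermediate
35 | tris(benzyl ether) of the target (free triol) | COc1cc([C@@H](O)[C@H](CO)c2cc(C[C@H]3COC(=O)[C@@H]3Cc3cc(OC)c4c(c3)[C@H](CO)[C@@H](c3ccc(OCc5ccccc5)c(OC)c3)O4)cc(OC)c2OCc2ccccc2)ccc1OCc1ccccc1 | intermediate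
36 | CNP0199264.2 | COc1cc([C@@H](O)[C@H](CO)c2cc(C[C@H]3COC(=O)[C@@H]3Cc3cc(OC)c4c(c3)[C@H](CO)[C@@H](c3ccc(O)c(OC)c3)O4)cc(OC)c2O)ccc1O | target

**Count and risks**

Total steps: 23. Longest linear sequence: 15 (steps 1, 10–20, 21–23); the east branch (steps 1–9) joins at step 21.

Step 14 (anti-aldol). The hindered ortho-benzyloxy arylacetyl imide may enolise or add sluggishly, reversible aldolisation may erode the anti:syn ratio, and Et3N may epimerise the acidic α-aryl centre. The fallback sets out from acid 17 (with aldehyde 21) and returns at diol 24. Acid 17 is joined to (R)-4-benzyloxazolidin-2-one as in step 13 to give the antipodal imide F1. A boron-mediated Evans syn-aldol (n-Bu2BOTf, i-Pr2NEt, CH2Cl2, −78 → 0 °C, then 21) should give the 2R,3R syn adduct F2, in which C8 is correct and C7 is epimeric. LiBH4 then gives the (1R,2S) syn diol F3. Selective benzoylation of the primary hydroxyl (BzCl, 2,4,6-collidine, −78 °C) gives the monobenzoate F4. Mitsunobu inversion of the benzylic carbinol with 4-nitrobenzoic acid (PPh3, DIAD) gives the inverted diester F5. K2CO3 in MeOH removes both esters and delivers 24.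

Step 4 (ring contraction). The electron-rich 2-aryl group may migrate instead of C4a (isoflavone formation), the ketone may be dehydrogenated to the flavone or only α-methoxylated, and acid-induced opening of the pyranone to the chalcone may erode the ee. The fallback sets out from 7 and returns at 8, reaching the same C4→C3 shift of C4a through a carbene. LiN(SiMe3)2 and CF3CO2CH2CF3 at −78 °C give the 3-trifluoroacetyl flavanone F6. Detrifluoroacetylative diazo transfer (MsN3, Et3N, H2O, MeCN) gives the 3-diazo flavanone F7. Irradiation at 365 nm in MeOH triggers the Wolff rearrangement; methanol traps the ring-contracted ketene as ester 8 together with its cis epimer F8, which catalytic DBU in MeOH converts into 8.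

Step 3 (asymmetric conjugate addition). Enantioselectivity or conversion may be insufficient with the 8-methoxychromone, the electron-rich boronic acid may protodeboronate or homocouple, and the flavanone may lose ee later by base-induced retro-oxa-Michael opening. The fallback sets out from ketone 2 (with aldehyde 21) and returns at 7. Claisen–Schmidt condensation (KOH, EtOH) gives the 2'-hydroxychalcone F9. NaOAc in refluxing EtOH cyclises it by oxa-Michael addition to the racemic flavanone F10. Kinetic resolution by asymmetric transfer hydrogenation (RuCl[(R,R)-TsDPEN](p-cymene), HCO2H/Et3N) should reduce the 2R enantiomer to the cis-flavan-4-ol F11 and leave (2S)-7, which is separated by chromatography.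

**Further compounds**

F1 | step 14 | (4R)-4-benzyl-3-[2-(2-benzyloxy-5-bromo-3-methoxyphenyl)acetyl]oxazolidin-2-one | O=C(Cc1cc(Br)cc(OC)c1OCc1ccccc1)N1[C@H](Cc2ccccc2)COC1=O
F2 | step 14 | (4R)-4-benzyl-3-[(2R,3R)-2-(2-benzyloxy-5-bromo-3-methoxyphenyl)-3-(4-benzyloxy-3-methoxyphenyl)-3-hydroxypropanoyl]oxazolidin-2-one (syn) | O=C([C@H](c1cc(Br)cc(OC)c1OCc1ccccc1)[C@@H](O)c1ccc(OCc2ccccc2)c(OC)c1)N1[C@H](Cc2ccccc2)COC1=O
F3 | step 14 | (1R,2S)-2-(2-benzyloxy-5-bromo-3-methoxyphenyl)-1-(4-benzyloxy-3-methoxyphenyl)propane-1,3-diol | COc1cc([C@H](O)[C@H](CO)c2cc(Br)cc(OC)c2OCc2ccccc2)ccc1OCc1ccccc1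
F4 | step 14 | (2S,3R)-2-(2-benzyloxy-5-bromo-3-methoxyphenyl)-3-(4-benzyloxy-3-methoxyphenyl)-3-hydroxypropyl benzoate | COc1cc([C@H](O)[C@H](COC(=O)c2ccccc2)c2cc(Br)cc(OC)c2OCc2ccccc2)ccc1OCc1ccccc1
F5 | step 14 | (1S,2S)-3-(benzoyloxy)-2-(2-benzyloxy-5-bromo-3-methoxyphenyl)-1-(4-benzyloxy-3-methoxyphenyl)propyl 4-nitrobenzoate | COc1cc([C@@H](OC(=O)c2ccc(cc2)[N+](=O)[O-])[C@H](COC(=O)c2ccccc2)c2cc(Br)cc(OC)c2OCc2ccccc2)ccc1OCc1ccccc1
F6 | step 4 | (2S)-2-(4-benzyloxy-3-methoxyphenyl)-6-bromo-8-methoxy-3-(trifluoroacetyl)chroman-4-one (C3 unassigned, enolised) | O=C1C(C(=O)C(F)(F)F)[C@@H](c2ccc(OCc3ccccc3)c(OC)c2)Oc2c(OC)cc(Br)cc12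
F7 | step 4 | (2R)-2-(4-benzyloxy-3-methoxyphenyl)-6-bromo-3-diazo-8-methoxychroman-4-one (same spatial arrangement at C2 as 7; descriptor changes by priority only) | O=C1C(=[N+]=[N-])[C@@H](c2ccc(OCc3ccccc3)c(OC)c2)Oc2c(OC)cc(Br)cc12
F8 | step 4 | methyl (2S,3R)-2-(4-benzyloxy-3-methoxyphenyl)-5-bromo-7-methoxy-2,3-dihydrobenzofuran-3-carboxylate (cis) | COC(=O)[C@@H]1c2cc(Br)cc(OC)c2O[C@@H]1c1ccc(OCc2ccccc2)c(OC)c1
F9 | step 3 | (E)-3-(4-benzyloxy-3-methoxyphenyl)-1-(5-bromo-2-hydroxy-3-methoxyphenyl)prop-2-en-1-one | O=C(/C=C/c1ccc(OCc2ccccc2)c(OC)c1)c1cc(Br)cc(OC)c1O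
F10 | step 3 | racemic 2-(4-benzyloxy-3-methoxyphenyl)-6-bromo-8-methoxychroman-4-one | O=C1CC(c2ccc(OCc3ccccc3)c(OC)c2)Oc2c(OC)cc(Br)cc12
F11 | step 3 | (2R,4R)-2-(4-benzyloxy-3-methoxyphenyl)-6-bromo-8-methoxychroman-4-ol (cis) | O[C@@H]1C[C@H](c2ccc(OCc3ccccc3)c(OC)c2)Oc2c(OC)cc(Br)cc12
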